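the same everywhere: left-handed substrate 0.59 M; right-handed substrate 0.59 M
- Saturday's: solid reagent 2.2 equiv; racemization catalyst 1.9 mol%; run made earlier
- Sunday's: solid reagent 2.2 equiv; racemization catalyst 3.6 mol%; run made earlier
- Tuesday's: solid reagent 2.2 equiv; racemization catalyst 4.4 mol%; run made earlier
- noon: solid reagent 2.20 equiv; racemization catalyst 5 mol%; time 4.0 h
- midnight: solid reagent 2.20 equiv; racemization catalyst 2.5 mol%; time 4.0 h

| run | time / h | right-handed substrate / % | left-handed substrate / % |
|---|---|---|---|
| Saturday's | 0.333 | 42.1 | 40.8 |
| Saturday's | 1.00 | 22.0 | 20.8 |
| Saturday's | 2.00 | 4.2 | 2.8 |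
| Saturday's | 3.00 | 1.5 | 2.6 |
| Saturday's | 4.00 | 0 | 0.3 |
| Sunday's | 0.333 | 40.8 | 43.1 |
| Sunday's | 1.00 | 22.2 | 20.4 |
| Sunday's | 2.00 | 5.2 | 6.1 |
| Sunday's | 3.00 | 0 | 0.5 |
| Sunday's | 4.00 | 1.0 | 2.4 |
| Tuesday's | 0.833 | 25.4 | 25.7 |
| Tuesday's | 1.50 | 8.7 | 11.7 |
| Tuesday's | 2.50 | 2.5 | 1.4 |
| Tuesday's | 3.00 | 0.6 | 1.8 |
| Tuesday's | 4.00 | 1.2 | 0.3 |

(standard deviation of a reading: 1 percentage point)

- partner is single-handed; left-handed substrate and right-handed substrate are mirror images of each other, charged as a racemate, each of them at the stated concentration
- given per volume of solution although it is solid: solid reagent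
- the analysis behind the earlier runs scatters by 1 percentage point, standard deviation
- at the start none of the solid reagent is in solution
- an excess is the difference of the two amounts in percent of their sum
- an excess is below zero if the other one leads
- the handed part of partner does not stay in what it makes, so the products of the two hands are mirror images too

- which of the two ends with the higher excess of right-handed substrate over left-handed substrate among what is left of the two ("neither" if they lie within 2 percentage points) (noon / midnight / neither)
- excess of right-handed substrate over left-handed substrate among what is left of the two at the end, noon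
- excess of right-handed substrate over left-handed substrate among what is left of the two at the end, midnight

1. Begin at the rate. In the first 0.333 h of Saturday's run, the pair (left-handed and right-handed substrate together) loses 0.514 h⁻¹ of its charge.

2. Late on, the loss slows with what is left. Between 1.50 h and 2.50 h, Tuesday's run reads 1.65 h⁻¹, with the scatter of its readings: this is the drain, the fraction of the remaining pair lost per hour.

3. Do not run that drain on unchanged. From 2.50 h to 4.00 h Tuesday's run reads 0.637 h⁻¹, lower by a factor 2.59. So take the residue from the last readings: at 4.00 h the pair averages 1.73% over the earlier runs.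

4. Put that back in. The scatter of 1 percentage point on each hand is more than an even share of this residue, so end readings say little about an excess.

5. Go round again with rates. Assume the excess is proportional to drain over swap between the hands, with the amount left not entering. Then readings with much left can guide the estimate for the end: Saturday's gives 2.80% at 1.00 h, Tuesday's −0.587% at 0.833 h. The signs differ, so I commit to about zero for noon and for midnight.

6. The forecast agrees: 0% for noon, 0% for midnight, neither ahead, holding that “any selectivity is either small or fully offset by racemization at these loadings”.

7. The flasks give 0.226% for noon and 0.364% for midnight, so neither leads.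

    racemization catalyst → spent catalyst (k = 4.34 × 10⁻⁵ min⁻¹)
    left-handed substrate + racemization catalyst ⇌ right-handed substrate + racemization catalyst, rate k2*[racemization catalyst]*[left-handed substrate] forward; the back reaction follows from the equilibrium constant (k = 51.5 L mol⁻¹ min⁻¹)
    partner + right-handed substrate → right-handed product (k = 0.0642 L mol⁻¹ min⁻¹)
    2 racemization catalyst ⇌ resting dimer, settled at all times (K = 37.9 L mol⁻¹)
    partner + left-handed substrate → left-handed product (k = 0.112 L mol⁻¹ min⁻¹)
    solid reagent ⇌ partner, rate k6*(cs6 - [partner]) while solid is left; crystals form when [partner] > cs6 (solubility = 0.560 M, k = 0.0380 min⁻¹)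

Midnight ends with a drain of 0.728 h⁻¹, the two rate constants averaged on c(partner) of 0.138 M. Noon's swap half-life, 0.46 min, is short against 4.0 h, though its selectivity factor is 1.74 and its product excess 26.9% after 1.00 h. The neighbour of midnight charged with 0.550 equiv of solid reagent has c(partner) of 7.11 × 10⁻⁹ M at 4.00 h. Its drain is 3.76 × 10⁻⁸ h⁻¹, a fraction 2.27 × 10⁻⁸ of Tuesday's 1.65 h⁻¹. Its excess is 0%, with 36.2% left-handed and 36.2% right-handed substrate.

The data come from a simulation on assumed constants, noise included.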